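**Plan** (numbering: C15 chain C1–C15 with C1≡C2, C3=C4, Br on C9 and C12; oxane = O–C6–C7–C8–C9–C10; oxocane = O–C7–C8–C9–C10–C11–C12–C13)
1. Late cuts: C1–C2 (Colvin alkyne), C3=C4 (cross-metathesis), C5–C6 (allylation of a C6 acetal), and both C–Br bonds (back to ketones at C9 and C12).
2. Central cut: C6–C7 and C11–C12 together, which opens both rings of the 2,7-dioxabicyclo[4.2.2]decane to an open-chain cross-conjugated dienone.
3. Enabling feature: C7 and C11 are the two β-carbons of one ketone at C9 (the future C9–Br). Their partners C6 and C12 each carry oxygen and so a hydridic C–H, so two α-oxy radicals can add Giese-fashion to the two arms of C7=C8–C9(=O)–C10=C11.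
4. Forward: ynone plus the (R)-butane-1,2-diol ether gives the alkoxy enone, then the α-methylene ketone; one photocatalytic step closes the oxane (C6–C7) and then the oxocane (C11–C12); then C6 allylation, reduction of both ketones, double SN2 bromination, enyne.
5. Stereochemistry: C13 from (R)-butane-1,2-diol; C7 and C10 from the cis bridge, gated by the C13 ethyl group; C6 from attack anti to the four-atom bridge; C9 and C12 from hydride delivery followed by inversion.

Key step: step 8

Step 1
Reactants: 1 methyl glycolate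
Product: 2 methyl 2-(methoxymethoxy)acetate
Conditions: MOMCl, i-Pr2NEt, CH2Cl2, 0 °C to rt
Reagents that add atoms: chloromethyl methyl ether, COCCl
Why: O-alkylation of the hydroxyl by the α-chloro ether (Williamson-type MOM ether formation); the O–CH2–O carbon introduced here becomes C6.

Step 2
Reactants: 2 methyl 2-(methoxymethoxy)acetate
Product: 3 N-methoxy-2-(methoxymethoxy)-N-methylacetamide
Conditions: MeNH(OMe)·HCl, i-PrMgCl, THF, −20 °C
Reagents that add atoms: N,O-dimethylhydroxylamine hydrochloride, CNOC.Cl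
Why: the chloromagnesium amide formed in the flask acylates on the ester (Weinreb amide formation), and the MOM acetal is inert to the base.

Step 3
Reactants: 3 N-methoxy-2-(methoxymethoxy)-N-methylacetamide
Product: 4 1-(methoxymethoxy)but-3-yn-2-one
Conditions: HC≡CMgBr, THF, −78 to 0 °C; cold aq. NaHSO4
Reagents that add atoms: ethynylmagnesium bromide, C#C[Mg]Br
Why: Weinreb ketone synthesis: the chelated tetrahedral adduct holds until the acidic quench, so the ynone (C7–C10) should form without over-addition.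

Step 4
Reactants: 5 (R)-butane-1,2-diol
Product: 6 (2R)-1-[(tert-butyldimethylsilyl)oxy]butan-2-ol
Conditions: TBSCl, imidazole, CH2Cl2, 0 °C
Reagents that add atoms: tert-butyldimethylsilyl chloride, CC(C)(C)[Si](C)(C)Cl
Why: the primary hydroxyl is silylated selectively on steric grounds, and the stereocentre (future C13) is not touched.

Step 5
Reactants: 6 (2R)-1-[(tert-butyldimethylsilyl)oxy]butan-2-ol; 4 1-(methoxymethoxy)but-3-yn-2-one
Product: 7 (E)-4-{[(2R)-1-[(tert-butyldimethylsilyl)oxy]butan-2-yl]oxy}-1-(methoxymethoxy)but-3-en-2-one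
Conditions: PMe3 (10 mol %), CH2Cl2, 0 °C to rt
Reagents that add atoms: none
Why: phosphine-catalysed oxa-Michael addition of the secondary alcohol to the terminal ynone should give the thermodynamically preferred (E)-β-alkoxy enone, which forms the O–C7 bond of the oxocane.

Step 6
Reactants: 7 (E)-4-{[(2R)-1-[(tert-butyldimethylsilyl)oxy]butan-2-yl]oxy}-1-(methoxymethoxy)but-3-en-2-one
Product: 9 (E)-5-{[(2R)-1-[(tert-butyldimethylsilyl)oxy]butan-2-yl]oxy}-2-(methoxymethoxy)penta-1,4-dien-3-one, via Mannich base 8 (not isolated)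
Conditions: (CH2O)n, i-Pr2NH·CF3CO2H, THF, 65 °C
Reagents that add atoms: formaldehyde (from paraformaldehyde), C=O
Why: Mannich reaction at the only enolisable carbon (C10, between the carbonyl and the MOM oxygen) followed by β-elimination of the amine gives the α-methylene ketone and introduces C11.

Step 7
Reactants: 9 (E)-5-{[(2R)-1-[(tert-butyldimethylsilyl)oxy]butan-2-yl]oxy}-2-(methoxymethoxy)penta-1,4-dien-3-one
Product: 10 (E)-5-{[(2R)-1-hydroxybutan-2-yl]oxy}-2-(methoxymethoxy)penta-1,4-dien-3-one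
Conditions: HF·pyridine, pyridine, THF, 0 °C
Reagents that add atoms: none
Why: fluoride cleaves the Si–O bond under buffered conditions that should spare the MOM acetal and the dienone; the alcohol is taken on at once.

Step 8
Reactants: 10 (E)-5-{[(2R)-1-hydroxybutan-2-yl]oxy}-2-(methoxymethoxy)penta-1,4-dien-3-one
Product: 12 (1S,3R,6R)-3-ethyl-4-hydroxy-8-methoxy-2,7-dioxabicyclo[4.2.2]decan-10-one, via monocyclic oxanone 11 (not isolated)
Conditions: (n-Bu4N)4[W10O32] (2 mol %), MeCN (5 mM), 390 nm LEDs, 25 °C, Ar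
Reagents that add atoms: none
Why: Proposed new method: the photoexcited decatungstate anion abstracts a hydridic hydrogen atom from the O–CH2–O carbon (C6) and from the carbinol CH2 (C12); each nucleophilic α-oxy radical adds to the β-carbon of one enone arm (C6 to C7, C12 to C11) and the α-keto radicals at C8 and C10 take the hydrogen atom back from the reduced polyoxometalate, so the whole step is a redox-neutral isomerisation; the closest known reaction type is the decatungstate-photocatalysed Giese hydroalkylation of enones with acetals and with alcohols, here used twice within one molecule. The oxane closes first in the 6-endo-trig mode to give 11, because the E double bond C7=C8 cannot be held in an eight-membered ring, and the oxocane then closes in the 8-endo-trig mode onto the exocyclic methylene C11. C10 is set by the bridge itself, since the four-atom bridge can only span cis from C7–O to C10; C7 is set by gating, since only the C7 epimer of 11 that lets the C13 ethyl group point away from the O–C6 bridge can bring C12 to C11, so the bicycle should form in the (1S,6R) series fixed by the (R) centre at C13, while C6 (acetal) and C12 (carbinol) arise as epimer pairs that are re-set in steps 9 to 11. The step needs site-selective hydrogen abstraction and β-selective addition: the acetal and carbinol C–H bonds are the most hydridic in 10, the C13–H bond is deactivated because its oxygen belongs to the vinylogous ester, and attack at the enone α-carbons is mismatched in polarity. High dilution and a short irradiation should keep intermolecular addition and reversible abstraction at the α-oxy C–H bonds of the product in check.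

Step 9
Reactants: 12 (1S,3R,6R)-3-ethyl-4-hydroxy-8-methoxy-2,7-dioxabicyclo[4.2.2]decan-10-one
Product: 13 (1S,3R,6R,8R)-3-ethyl-4-hydroxy-8-(prop-2-en-1-yl)-2,7-dioxabicyclo[4.2.2]decan-10-one
Conditions: allylSiMe3, Me3SiOTf (20 mol %), MeCN, −40 °C; aq. NaHCO3
Reagents that add atoms: allyltrimethylsilane, C=CC[Si](C)(C)C
Why: Hosomi–Sakurai allylation of the cyclic methyl acetal through the C6 oxocarbenium ion; the silane should attack trans to the C7–O bond, on the face away from the four-atom bridge, which sets C6 (locant 8, R) and removes the anomeric mixture.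

Step 10
Reactants: 13 (1S,3R,6R,8R)-3-ethyl-4-hydroxy-8-(prop-2-en-1-yl)-2,7-dioxabicyclo[4.2.2]decan-10-one
Product: 14 (1S,3R,6R,8R)-3-ethyl-8-(prop-2-en-1-yl)-2,7-dioxabicyclo[4.2.2]decane-4,10-dione
Conditions: Dess–Martin periodinane, NaHCO3, CH2Cl2, 0 °C to rt
Reagents that add atoms: none
Why: Dess–Martin oxidation of the secondary carbinol converges both C12 epimers on one diketone under neutral conditions that should avoid β-elimination of the C7 alkoxy group and enolisation toward C13.

Step 11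
Reactants: 14 (1S,3R,6R,8R)-3-ethyl-8-(prop-2-en-1-yl)-2,7-dioxabicyclo[4.2.2]decane-4,10-dione
Product: 15 (1S,3R,4R,6R,8R,10R)-3-ethyl-8-(prop-2-en-1-yl)-2,7-dioxabicyclo[4.2.2]decane-4,10-diol
Conditions: Li[HB(s-Bu)3], THF, −78 °C; aq. NH4Cl
Reagents that add atoms: none
Why: the bulky hydride should reach each carbonyl from its open face (C9 from the side of the O–C6 bridge, away from the four-atom bridge; C12 anti to the C13 ethyl group in the Felkin–Anh sense), which gives the (4R,10R)-diol.

Step 12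
Reactants: 15 (1S,3R,4R,6R,8R,10R)-3-ethyl-8-(prop-2-en-1-yl)-2,7-dioxabicyclo[4.2.2]decane-4,10-diol
Product: 16 (1S,3R,4S,6R,8R,10S)-4,10-dibromo-3-ethyl-8-(prop-2-en-1-yl)-2,7-dioxabicyclo[4.2.2]decane
Conditions: CBr4, P(n-Oct)3, toluene, 70 °C
Reagents that add atoms: carbon tetrabromide, BrC(Br)(Br)Br
Why: double Appel reaction: each alkoxyphosphonium ion is displaced by bromide in an SN2 step, so both carbinol centres should invert to the (4S,10S) configuration of the target.

Step 13
Reactants: 16 (1S,3R,4S,6R,8R,10S)-4,10-dibromo-3-ethyl-8-(prop-2-en-1-yl)-2,7-dioxabicyclo[4.2.2]decane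
Product: 17 (2E)-4-[(1S,3R,4S,6R,8R,10S)-4,10-dibromo-3-ethyl-2,7-dioxabicyclo[4.2.2]decan-8-yl]but-2-enal
Conditions: (E)-but-2-enal (5 equiv), second-generation Hoveyda–Grubbs catalyst (5 mol %), CH2Cl2, 40 °C
Reagents that add atoms: (E)-but-2-enal, C/C=C/C=O
Why: olefin cross-metathesis of the terminal alkene with the electron-poor enal, which should be E-selective under thermodynamic control and leave the secondary bromides alone.

Step 14
Reactants: 17 (2E)-4-[(1S,3R,4S,6R,8R,10S)-4,10-dibromo-3-ethyl-2,7-dioxabicyclo[4.2.2]decan-8-yl]but-2-enal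
Product: 18 (1S,3R,4S,6R,8R,10S)-4,10-dibromo-3-ethyl-8-[(2E)-pent-2-en-4-yn-1-yl]-2,7-dioxabicyclo[4.2.2]decane
Conditions: Me3SiCHN2, LiN(i-Pr)2, THF, −78 to 0 °C; aq. NH4Cl
Reagents that add atoms: trimethylsilyldiazomethane, C[Si](C)(C)C=[N+]=[N-]
Why: Colvin rearrangement: the lithiated diazo compound adds to the aldehyde, Peterson elimination and loss of N2 give an alkylidene carbene, and its 1,2-hydrogen shift delivers the terminal alkyne while the E-alkene and the bromides stay untouched at low temperature.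

**Compound list**
1 | methyl glycolate | COC(=O)CO | starting material
2 | methyl 2-(methoxymethoxy)acetate | COCOCC(=O)OC | intermediate
3 | N-methoxy-2-(methoxymethoxy)-N-methylacetamide | COCOCC(=O)N(C)OC | intermediate
4 | 1-(methoxymethoxy)but-3-yn-2-one | C#CC(=O)COCOC | intermediate
5 | (R)-butane-1,2-diol | CC[C@@H](O)CO | starting material
6 | (2R)-1-[(tert-butyldimethylsilyl)oxy]butan-2-ol | CC[C@@H](O)CO[Si](C)(C)C(C)(C)C | intermediate
7 | (E)-4-{[(2R)-1-[(tert-butyldimethylsilyl)oxy]butan-2-yl]oxy}-1-(methoxymethoxy)but-3-en-2-one | CC[C@H](CO[Si](C)(C)C(C)(C)C)O/C=C/C(=O)COCOC | intermediate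
8 | (E)-5-{[(2R)-1-[(tert-butyldimethylsilyl)oxy]butan-2-yl]oxy}-1-(diisopropylamino)-2-(methoxymethoxy)pent-4-en-3-one (Mannich base, epimers at C2) | CC[C@H](CO[Si](C)(C)C(C)(C)C)O/C=C/C(=O)C(CN(C(C)C)C(C)C)OCOC | intermediate (not isolated)
9 | (E)-5-{[(2R)-1-[(tert-butyldimethylsilyl)oxy]butan-2-yl]oxy}-2-(methoxymethoxy)penta-1,4-dien-3-one | CC[C@H](CO[Si](C)(C)C(C)(C)C)O/C=C/C(=O)C(=C)OCOC | intermediate
10 | (E)-5-{[(2R)-1-hydroxybutan-2-yl]oxy}-2-(methoxymethoxy)penta-1,4-dien-3-one | CC[C@H](CO)O/C=C/C(=O)C(=C)OCOC | intermediate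
11 | (5S)-5-{[(2R)-1-hydroxybutan-2-yl]oxy}-6-methoxy-2-methylideneoxan-3-one (epimers at C6) | COC1OC(=C)C(=O)C[C@@H]1O[C@H](CC)CO | intermediate (not isolated)
12 | (1S,3R,6R)-3-ethyl-4-hydroxy-8-methoxy-2,7-dioxabicyclo[4.2.2]decan-10-one (epimers at C4 and C8) | COC1O[C@@H]2CC(O)[C@@H](CC)O[C@H]1CC2=O | intermediate
13 | (1S,3R,6R,8R)-3-ethyl-4-hydroxy-8-(prop-2-en-1-yl)-2,7-dioxabicyclo[4.2.2]decan-10-one (epimers at C4) | C=CC[C@H]1O[C@@H]2CC(O)[C@@H](CC)O[C@H]1CC2=O | intermediate
14 | (1S,3R,6R,8R)-3-ethyl-8-(prop-2-en-1-yl)-2,7-dioxabicyclo[4.2.2]decane-4,10-dione | C=CC[C@H]1O[C@@H]2CC(=O)[C@@H](CC)O[C@H]1CC2=O | intermediate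
15 | (1S,3R,4R,6R,8R,10R)-3-ethyl-8-(prop-2-en-1-yl)-2,7-dioxabicyclo[4.2.2]decane-4,10-diol | C=CC[C@H]1O[C@@H]2C[C@@H](O)[C@@H](CC)O[C@H]1C[C@H]2O | intermediate
16 | (1S,3R,4S,6R,8R,10S)-4,10-dibromo-3-ethyl-8-(prop-2-en-1-yl)-2,7-dioxabicyclo[4.2.2]decane | C=CC[C@H]1O[C@@H]2C[C@H](Br)[C@@H](CC)O[C@H]1C[C@@H]2Br | intermediate
17 | (2E)-4-[(1S,3R,4S,6R,8R,10S)-4,10-dibromo-3-ethyl-2,7-dioxabicyclo[4.2.2]decan-8-yl]but-2-enal | O=C/C=C/C[C@H]1O[C@@H]2C[C@H](Br)[C@@H](CC)O[C@H]1C[C@@H]2Br | intermediate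
18 | (1S,3R,4S,6R,8R,10S)-4,10-dibromo-3-ethyl-8-[(2E)-pent-2-en-4-yn-1-yl]-2,7-dioxabicyclo[4.2.2]decane | C#C/C=C/C[C@H]1O[C@@H]2C[C@H](Br)[C@@H](CC)O[C@H]1C[C@@H]2Br | target

Total steps: 14. Longest linear sequence: 13 steps (steps 1 to 3, then 5 to 14).

**Steps most likely to fail**

1. Step 8 (Proposed new method). What may go wrong:
   - the hydrogen atom returns to C12 faster than the slow eight-membered closure;
   - abstraction also takes place at the tertiary C13–H or C7–H once the oxane has formed, which would erode configuration;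
   - the first closure shows no facial bias, so that the part of 11 whose ethyl group is turned to the O–C6 bridge cannot bridge;
   - the free hydroxyl of 10 adds to its own alkoxy enone before irradiation.

   Fallback (known reaction types only; sets out from 5 and comes back at 13): the rings are made through C–O bonds around a furan instead. 5 is silylated twice (Et3SiCl, imidazole) to (2R)-1,2-bis[(triethylsilyl)oxy]butane F1, whose primary silyl ether is oxidised directly under Swern conditions to (2R)-2-[(triethylsilyl)oxy]butanal F2. Felkin–Anh-controlled aldol addition of the lithium enolate of 2-acetylfuran (LiN(i-Pr)2, THF, −78 °C) gives (3S,4R)-1-(furan-2-yl)-3-hydroxy-4-[(triethylsilyl)oxy]hexan-1-one F3. Narasaka–Prasad reduction (Et2BOMe, NaBH4) gives the syn-diol (1R,3S,4R)-1-(furan-2-yl)-4-[(triethylsilyl)oxy]hexane-1,3-diol F4. Achmatowicz rearrangement (N-bromosuccinimide, NaHCO3, aqueous THF) gives the pyranone hemiacetal (2R)-6-hydroxy-2-{(2S,3R)-2-hydroxy-3-[(triethylsilyl)oxy]pentyl}-2H-pyran-3(6H)-one F5, which camphorsulfonic acid closes to the bicyclic ketal (1R,3S,5R)-3-{(1R)-1-[(triethylsilyl)oxy]propyl}-2,9-dioxabicyclo[3.3.1]non-7-en-6-one F6. Bu4NF removes the silyl group to give (1R,3S,5R)-3-[(1R)-1-hydroxypropyl]-2,9-dioxabicyclo[3.3.1]non-7-en-6-one F7 (not isolated), whose hydroxyl adds to the enone carbon C7 in a six-membered oxa-Michael closure to give the cage ketone (1S,3R,4S,6R,8R)-3-ethyl-4,8-epoxy-2,7-dioxabicyclo[4.2.2]decan-10-one F8. Hosomi–Sakurai opening of the cage acetal at C6 (allylSiMe3, Me3SiOTf, MeCN, −40 °C), anti to the departing oxygen, gives 13 as its (4S) epimer.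

2. Step 12. What may go wrong: a ring oxygen β to the activated carbinol takes part in the ionisation (bridged oxonium ion), which leads to retention or to a rearranged ether, or the alkoxyphosphonium ion eliminates.

   Fallback (sets out from 15 and comes back at 16): activation and substitution are separated and taken off the phosphonium manifold. Tf2O and pyridine in CH2Cl2 at −20 °C convert 15 into (1S,3R,4R,6R,8R,10R)-3-ethyl-8-(prop-2-en-1-yl)-2,7-dioxabicyclo[4.2.2]decane-4,10-diyl bis(trifluoromethanesulfonate) F9, which is displaced twice with inversion by Bu4NBr in toluene at 0 °C to give 16.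

3. Step 11. What may go wrong: hydride delivery from the unwanted face at C9, at C12 or at both.

   Fallback (sets out from 14 and comes back at 15): the configuration is corrected after the reduction instead of being controlled in it. NaBH4 in MeOH gives the epimeric diol (1S,3R,4S,6R,8R,10S)-3-ethyl-8-(prop-2-en-1-yl)-2,7-dioxabicyclo[4.2.2]decane-4,10-diol F10. Mitsunobu reaction (4-nitrobenzoic acid, PPh3, diisopropyl azodicarboxylate) inverts both centres to (1S,3R,4R,6R,8R,10R)-3-ethyl-8-(prop-2-en-1-yl)-2,7-dioxabicyclo[4.2.2]decane-4,10-diyl bis(4-nitrobenzoate) F11, and K2CO3 in MeOH releases 15.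

Further compounds
F1 | step 8 | (2R)-1,2-bis[(triethylsilyl)oxy]butane | CC[C@@H](O[Si](CC)(CC)CC)CO[Si](CC)(CC)CC
F2 | step 8 | (2R)-2-[(triethylsilyl)oxy]butanal | CC[C@@H](O[Si](CC)(CC)CC)C=O
F3 | step 8 | (3S,4R)-1-(furan-2-yl)-3-hydroxy-4-[(triethylsilyl)oxy]hexan-1-one | O=C(c1ccco1)C[C@H](O)[C@@H](CC)O[Si](CC)(CC)CC
F4 | step 8 | (1R,3S,4R)-1-(furan-2-yl)-4-[(triethylsilyl)oxy]hexane-1,3-diol | O[C@@H](c1ccco1)C[C@H](O)[C@@H](CC)O[Si](CC)(CC)CC
F5 | step 8 | (2R)-6-hydroxy-2-{(2S,3R)-2-hydroxy-3-[(triethylsilyl)oxy]pentyl}-2H-pyran-3(6H)-one (epimers at C6) | O=C1C=CC(O)O[C@@H]1C[C@H](O)[C@@H](CC)O[Si](CC)(CC)CC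
F6 | step 8 | (1R,3S,5R)-3-{(1R)-1-[(triethylsilyl)oxy]propyl}-2,9-dioxabicyclo[3.3.1]non-7-en-6-one | O=C1C=C[C@H]2O[C@@H]1C[C@H](O2)[C@@H](CC)O[Si](CC)(CC)CC
F7 | step 8 | (1R,3S,5R)-3-[(1R)-1-hydroxypropyl]-2,9-dioxabicyclo[3.3.1]non-7-en-6-one | O=C1C=C[C@H]2O[C@@H]1C[C@H](O2)[C@@H](CC)O
F8 | step 8 | (1S,3R,4S,6R,8R)-3-ethyl-4,8-epoxy-2,7-dioxabicyclo[4.2.2]decan-10-one | O=C1C[C@H]2[C@H]3O[C@@H]1C[C@H](O3)[C@@H](CC)O2
F9 | step 12 | (1S,3R,4R,6R,8R,10R)-3-ethyl-8-(prop-2-en-1-yl)-2,7-dioxabicyclo[4.2.2]decane-4,10-diyl bis(trifluoromethanesulfonate) | C=CC[C@H]1O[C@@H]2C[C@@H](OS(=O)(=O)C(F)(F)F)[C@@H](CC)O[C@H]1C[C@H]2OS(=O)(=O)C(F)(F)F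
F10 | step 11 | (1S,3R,4S,6R,8R,10S)-3-ethyl-8-(prop-2-en-1-yl)-2,7-dioxabicyclo[4.2.2]decane-4,10-diol | C=CC[C@H]1O[C@@H]2C[C@H](O)[C@@H](CC)O[C@H]1C[C@@H]2O
F11 | step 11 | (1S,3R,4R,6R,8R,10R)-3-ethyl-8-(prop-2-en-1-yl)-2,7-dioxabicyclo[4.2.2]decane-4,10-diyl bis(4-nitrobenzoate) | C=CC[C@H]1O[C@@H]2C[C@@H](OC(=O)c3ccc(cc3)[N+](=O)[O-])[C@@H](CC)O[C@H]1C[C@H]2OC(=O)c1ccc(cc1)[N+](=O)[O-]
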